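**Retrosynthetic overview**

1. The last step removes all protecting groups (three MOM ethers, one tertiary TBS ether) from a fully assembled (2S)-flavanone.
2. Ring C is the only ring of the target closed in the route, and it closes at the C4–C4a bond: an aryne of ring A (triple bond C4a≡C8a) takes the alkoxide oxygen of an (S)-β-oxy Weinreb amide at C8a (O1–C8a), and the C4a carbanion then attacks the amide carbonyl (C4) in the same flask.
3. Enabling feature: in the phloroglucinol ring A the oxygen on C5 stands next to C4a, so the C4a≡C8a aryne is polarised to accept O1 at C8a and to carry the carbanion at C4a, which lies a six-membered ring away from C4. The C2–O bond is never broken, so the (S) configuration set by asymmetric transfer hydrogenation is carried through.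
4. Ring A piece: phloroglucinol and acrylic acid give a dihydrocoumarin (a temporary lactone ring that singles out the C8a oxygen); MeMgBr opens it to the 3-hydroxy-3-methylbutyl chain; carbamate-directed ortho-silylation puts TMS on C4a; triflation follows.
5. Ring B piece: the dimethylpyran ring is bought in as 7-hydroxy-2,2-dimethylchroman-4-one, then ortho-formylation, Weinreb acetate aldol, oxidation and asymmetric reduction. Ring order: pyran ring (from the start), temporary lactone (step 1, opened in step 3), ring C (step 14).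

Key step: step 14

Assumption: anhydrous phloroglucinol, 7-hydroxy-2,2-dimethylchroman-4-one and N-methoxy-N-methylacetamide are taken as catalogue compounds; flavanone numbering (O1, C2, C3, C4, C4a, C5 to C8, C8a) is used for ring positions throughout.

**Route**

Step 1
Reactants: 1 phloroglucinol; 2 acrylic acid
Product: 4 5,7-dihydroxychroman-2-one, via 3-(2,4,6-trihydroxyphenyl)propanoic acid 3 (not isolated)
Conditions: Amberlyst-15, toluene/1,4-dioxane, reflux (Dean–Stark)
Reagents that add atoms: none
Why: Acid-catalysed conjugate hydroarylation of acrylic acid by the very nucleophilic phloroglucinol ring (Friedel–Crafts alkylation) followed by lactonisation; the three ring CH positions are equivalent, and the lactone marks one of the two oxygens flanking the new side chain as the future C8a oxygen.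

Step 2
Reactants: 4 5,7-dihydroxychroman-2-one
Product: 5 5,7-bis(methoxymethoxy)chroman-2-one
Conditions: MOMCl, i-Pr2NEt, CH2Cl2, 0 °C → rt
Reagents that add atoms: chloromethyl methyl ether (MOMCl), COCCl
Why: O-Alkylation of the two free phenols with MOMCl under a hindered amine base (acetal protection) should leave the aryl lactone intact.

Step 3
Reactants: 5 5,7-bis(methoxymethoxy)chroman-2-one
Product: 7 2-(3-hydroxy-3-methylbutyl)-3,5-bis(methoxymethoxy)phenol, via bromomagnesium phenoxide of the methyl ketone 6 (not isolated)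
Conditions: MeMgBr (3 equiv), THF, 0 °C → rt; sat. aq NH4Cl
Reagents that add atoms: methylmagnesium bromide, C[Mg]Br
Why: Double Grignard addition to the aryl lactone builds the tertiary carbinol of the side chain and releases only the phenol that was the lactone oxygen, the MOM ethers being inert.

Step 4
Reactants: 7 2-(3-hydroxy-3-methylbutyl)-3,5-bis(methoxymethoxy)phenol
Product: 8 2-(3-hydroxy-3-methylbutyl)-3,5-bis(methoxymethoxy)phenyl N-isopropylcarbamate
Conditions: i-PrNCO, Et3N (cat.), CH2Cl2, rt
Reagents that add atoms: isopropyl isocyanate, CC(C)N=C=O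
Why: Base-catalysed addition of the phenol to the isocyanate should give the aryl carbamate, the hindered tertiary alcohol reacting far more slowly.

Step 5
Reactants: 8 2-(3-hydroxy-3-methylbutyl)-3,5-bis(methoxymethoxy)phenyl N-isopropylcarbamate
Product: 12 2-[3-(tert-butyldimethylsilyloxy)-3-methylbutyl]-3,5-bis(methoxymethoxy)-6-(trimethylsilyl)phenyl N-isopropylcarbamate, via N,O-bis(tert-butyldimethylsilyl) carbamate 9 (not isolated), via ortho-lithiated carbamate 10 (not isolated), via C-silylated N-silyl carbamate 11 (not isolated)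
Conditions: TBSOTf (2.3 equiv), TMEDA, Et2O, 0 °C → rt; n-BuLi, TMEDA, −78 °C; TMSCl, −78 °C → rt; MeOH, then sat. aq NH4Cl
Reagents that add atoms: tert-butyldimethylsilyl trifluoromethanesulfonate (TBSOTf), CC(C)(C)[Si](C)(C)OS(=O)(=O)C(F)(F)F; chlorotrimethylsilane (TMSCl), C[Si](C)(C)Cl
Why: Directed ortho-metalation, in which TBSOTf caps the tertiary alcohol and the carbamate N–H in the flask, the N-silyl carbamate (the strongest directing group present) steers n-BuLi to its only free ortho CH (also flanked by a MOM ether), TMSCl silylates the aryllithium and the N–Si bond is hydrolysed on the non-acidic work-up.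

Step 6
Reactants: 12 2-[3-(tert-butyldimethylsilyloxy)-3-methylbutyl]-3,5-bis(methoxymethoxy)-6-(trimethylsilyl)phenyl N-isopropylcarbamate
Product: 14 2-[3-(tert-butyldimethylsilyloxy)-3-methylbutyl]-3,5-bis(methoxymethoxy)-6-(trimethylsilyl)phenyl trifluoromethanesulfonate, via ortho-silylphenol 13 (not isolated)
Conditions: DBU, Et2NH, MeCN, 40 °C; then PhNTf2, rt
Reagents that add atoms: N-phenylbis(trifluoromethanesulfonimide) (PhNTf2), O=S(=O)(N(c1ccccc1)S(=O)(=O)C(F)(F)F)C(F)(F)F
Why: E1cB cleavage of the N–H carbamate (isopropyl isocyanate trapped by Et2NH as the urea) frees the phenoxide, which is triflated in the same flask to the ortho-silylaryl triflate, the standard fluoride-triggered aryne precursor.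

Step 7
Reactants: 15 7-hydroxy-2,2-dimethylchroman-4-one
Product: 17 2,2-dimethyl-2H-chromen-7-ol, via 2,2-dimethylchromane-4,7-diol 16 (not isolated)
Conditions: LiAlH4, THF, 0 °C → reflux; 1 M HCl work-up; then p-TsOH (cat.), toluene, 60 °C
Reagents that add atoms: none
Why: Hydride reduction of the aryl ketone and acid-catalysed E1 dehydration of the benzylic alcohol, assisted by the para hydroxy group, should give the conjugated 2H-chromene.

Step 8
Reactants: 17 2,2-dimethyl-2H-chromen-7-ol
Product: 18 7-hydroxy-2,2-dimethyl-2H-chromene-6-carbaldehyde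
Conditions: MgCl2, Et3N, (CH2O)n, MeCN, reflux
Reagents that add atoms: paraformaldehyde (as formaldehyde), C=O
Why: Magnesium-phenoxide-mediated ortho-formylation (Casnati–Skattebøl reaction) is ortho-specific, and of the two ortho positions the unhindered C6 (para to the pyran oxygen) should be taken in preference to C8 between the two oxygens, as with 3-alkoxyphenols.

Step 9
Reactants: 18 7-hydroxy-2,2-dimethyl-2H-chromene-6-carbaldehyde
Product: 19 7-(methoxymethoxy)-2,2-dimethyl-2H-chromene-6-carbaldehyde
Conditions: MOMCl, i-Pr2NEt, CH2Cl2, 0 °C → 40 °C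
Reagents that add atoms: chloromethyl methyl ether (MOMCl), COCCl
Why: O-Alkylation of the hydrogen-bonded phenol with MOMCl (acetal protection) removes the only acidic OH before the enolate and aryne chemistry.

Step 10
Reactants: 19 7-(methoxymethoxy)-2,2-dimethyl-2H-chromene-6-carbaldehyde; 20 N-methoxy-N-methylacetamide
Product: 22 racemic 3-hydroxy-N-methoxy-3-[7-(methoxymethoxy)-2,2-dimethyl-2H-chromen-6-yl]-N-methylpropanamide, via lithium enolate 21 (not isolated)
Conditions: LiN(i-Pr)2, THF, −78 °C; then 19, −78 °C; sat. aq NH4Cl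
Reagents that add atoms: none
Why: Aldol addition of the preformed lithium enolate of the Weinreb acetamide to the non-enolisable aldehyde gives the β-hydroxy amide, whose stereocentre is erased in the next step.

Step 11
Reactants: 22 racemic 3-hydroxy-N-methoxy-3-[7-(methoxymethoxy)-2,2-dimethyl-2H-chromen-6-yl]-N-methylpropanamide
Product: 23 N-methoxy-3-[7-(methoxymethoxy)-2,2-dimethyl-2H-chromen-6-yl]-N-methyl-3-oxopropanamide
Conditions: Dess–Martin periodinane, CH2Cl2, 0 °C → rt
Reagents that add atoms: none
Why: Dess–Martin oxidation of the benzylic secondary alcohol to the β-keto amide proceeds under near-neutral conditions that should leave the chromene and the MOM ether alone.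

Step 12
Reactants: 23 N-methoxy-3-[7-(methoxymethoxy)-2,2-dimethyl-2H-chromen-6-yl]-N-methyl-3-oxopropanamide
Product: 24 (3S)-3-hydroxy-N-methoxy-3-[7-(methoxymethoxy)-2,2-dimethyl-2H-chromen-6-yl]-N-methylpropanamide
Conditions: RuCl[(S,S)-TsDPEN](p-cymene) (1 mol %), HCO2H/Et3N (5:2), CH2Cl2, 30 °C
Reagents that add atoms: none
Why: Noyori–Ikariya asymmetric transfer hydrogenation of the aryl ketone, in which hydride is delivered to the face set by the CH/π contact between the η6-arene of the catalyst and the substrate aryl ring, so that the (S,S)-ligand should give the (S)-carbinol (the future C2) as for acetophenone-type ketones while the chromene C=C is not touched.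

Step 13
Reactants: 24 (3S)-3-hydroxy-N-methoxy-3-[7-(methoxymethoxy)-2,2-dimethyl-2H-chromen-6-yl]-N-methylpropanamide
Product: 25 (3S)-N-methoxy-3-[7-(methoxymethoxy)-2,2-dimethyl-2H-chromen-6-yl]-N-methyl-3-(trimethylsilyloxy)propanamide
Conditions: TMSCl, imidazole, CH2Cl2, 0 °C
Reagents that add atoms: chlorotrimethylsilane (TMSCl), C[Si](C)(C)Cl
Why: Silylation of the secondary alcohol turns it into a proton-free latent alkoxide for the key step without touching the stereocentre.

Step 14
Reactants: 25 (3S)-N-methoxy-3-[7-(methoxymethoxy)-2,2-dimethyl-2H-chromen-6-yl]-N-methyl-3-(trimethylsilyloxy)propanamide; 14 2-[3-(tert-butyldimethylsilyloxy)-3-methylbutyl]-3,5-bis(methoxymethoxy)-6-(trimethylsilyl)phenyl trifluoromethanesulfonate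
Product: 30 (2S)-8-[3-(tert-butyldimethylsilyloxy)-3-methylbutyl]-5,7-bis(methoxymethoxy)-2-[7-(methoxymethoxy)-2,2-dimethyl-2H-chromen-6-yl]chroman-4-one, via aryne 26 (not isolated), via cesium alkoxide 27 (not isolated), via aryl carbanion 28 (not isolated), via cesium hemiaminal alkoxide 29 (not isolated)
Conditions: CsF (4 equiv), 18-crown-6, THF, −20 °C → rt; sat. aq NH4Cl, 0 °C
Reagents that add atoms: none
Why: Proposed new method: fluoride removes the aryl TMS group of 14 (loss of triflate gives aryne 26, whose triple bond lies between C8a and C4a of ring A) and also the O–TMS group of 25, so that cesium alkoxide 27 forms without any proton source; 27 adds through oxygen to C8a, and the resulting C4a carbanion 28 attacks the Weinreb carbonyl (C4) to close ring C at the C4–C4a bond, hemiaminal 29 releasing the ketone only on the mildly acidic quench. The closest known reaction type is the fluoride-triggered annulation of arynes with methyl salicylates to xanthones (heteroatom addition to the aryne, then intramolecular acylation of the aryl anion), extended here from a phenoxide/ester pair to an aliphatic alkoxide/Weinreb amide pair. Ring C closes by a 6-exo-trig attack of the aryl carbanion on the amide C=O. No stereocentre of the product is created: C2 keeps the (S) configuration from step 12 because its C–O bond is never broken, the temporary C4 centre of 29 disappears on work-up, and holding the product as 29 keeps the base-labile flavanone (retro-oxa-Michael opening to the chalcone) away from alkoxide. The step needs attack of oxygen at C8a and not at C4a, which the C5 methoxymethoxy group next to C4a should secure by polarising the aryne (attack at the distal carbon, carbanion ortho to oxygen) more strongly than the C8 side chain hinders it. It also needs acylation to outrun protonation of 28, which the aprotic release of 27 from the silyl ether (in place of the free alcohol) is designed to secure.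

Step 15
Reactants: 30 (2S)-8-[3-(tert-butyldimethylsilyloxy)-3-methylbutyl]-5,7-bis(methoxymethoxy)-2-[7-(methoxymethoxy)-2,2-dimethyl-2H-chromen-6-yl]chroman-4-one
Product: 32 (2S)-5,7-dihydroxy-2-(7-hydroxy-2,2-dimethyl-2H-chromen-6-yl)-8-(3-hydroxy-3-methylbutyl)chroman-4-one, via tris(trimethylsilyl) ether 31 (not isolated)
Conditions: TMSOTf, 2,2'-bipyridyl, MeCN, 0 °C → rt; then HF·pyridine, pyridine, THF, 0 °C → rt; aq NaHCO3
Reagents that add atoms: none
Why: Silyl triflate/bipyridyl activation should convert each aryl MOM ether into the aryl TMS ether under buffered aprotic conditions (acetal cleavage without Brønsted acid, so that the C2 benzylic ether, the chromene and the side chain are not ionised), and buffered HF then cleaves all four Si–O bonds, the tertiary one last.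

**Compound list**

1 | phloroglucinol | Oc1cc(O)cc(O)c1 | starting material
2 | acrylic acid | C=CC(=O)O | starting material
3 | 3-(2,4,6-trihydroxyphenyl)propanoic acid | OC(=O)CCc1c(O)cc(O)cc1O | intermediate
4 | 5,7-dihydroxychroman-2-one | O=C1CCc2c(O)cc(O)cc2O1 | intermediate
5 | 5,7-bis(methoxymethoxy)chroman-2-one | O=C1CCc2c(OCOC)cc(OCOC)cc2O1 | intermediate
6 | bromomagnesium 3,5-bis(methoxymethoxy)-2-(3-oxobutyl)phenoxide | CC(=O)CCc1c(O[Mg]Br)cc(OCOC)cc1OCOC | intermediate
7 | 2-(3-hydroxy-3-methylbutyl)-3,5-bis(methoxymethoxy)phenol | CC(C)(O)CCc1c(O)cc(OCOC)cc1OCOC | intermediate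
8 | 2-(3-hydroxy-3-methylbutyl)-3,5-bis(methoxymethoxy)phenyl N-isopropylcarbamate | CC(C)NC(=O)Oc1cc(OCOC)cc(OCOC)c1CCC(C)(C)O | intermediate
9 | 2-[3-(tert-butyldimethylsilyloxy)-3-methylbutyl]-3,5-bis(methoxymethoxy)phenyl N-(tert-butyldimethylsilyl)-N-isopropylcarbamate | CC(C)N(C(=O)Oc1cc(OCOC)cc(OCOC)c1CCC(C)(C)O[Si](C)(C)C(C)(C)C)[Si](C)(C)C(C)(C)C | intermediate
10 | 6-lithio derivative of 9 (lithium on the ring carbon between the carbamate and a MOM ether) | CC(C)N(C(=O)Oc1c([Li])c(OCOC)cc(OCOC)c1CCC(C)(C)O[Si](C)(C)C(C)(C)C)[Si](C)(C)C(C)(C)C | intermediate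
11 | 6-(trimethylsilyl) derivative of 9 | CC(C)N(C(=O)Oc1c([Si](C)(C)C)c(OCOC)cc(OCOC)c1CCC(C)(C)O[Si](C)(C)C(C)(C)C)[Si](C)(C)C(C)(C)C | intermediate
12 | 2-[3-(tert-butyldimethylsilyloxy)-3-methylbutyl]-3,5-bis(methoxymethoxy)-6-(trimethylsilyl)phenyl N-isopropylcarbamate | CC(C)NC(=O)Oc1c([Si](C)(C)C)c(OCOC)cc(OCOC)c1CCC(C)(C)O[Si](C)(C)C(C)(C)C | intermediate
13 | 2-[3-(tert-butyldimethylsilyloxy)-3-methylbutyl]-3,5-bis(methoxymethoxy)-6-(trimethylsilyl)phenol | Oc1c([Si](C)(C)C)c(OCOC)cc(OCOC)c1CCC(C)(C)O[Si](C)(C)C(C)(C)C | intermediate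
14 | 2-[3-(tert-butyldimethylsilyloxy)-3-methylbutyl]-3,5-bis(methoxymethoxy)-6-(trimethylsilyl)phenyl trifluoromethanesulfonate | O=S(=O)(Oc1c([Si](C)(C)C)c(OCOC)cc(OCOC)c1CCC(C)(C)O[Si](C)(C)C(C)(C)C)C(F)(F)F | intermediate
15 | 7-hydroxy-2,2-dimethylchroman-4-one | CC1(C)CC(=O)c2ccc(O)cc2O1 | starting material
16 | racemic 2,2-dimethylchromane-4,7-diol | CC1(C)CC(O)c2ccc(O)cc2O1 | intermediate
17 | 2,2-dimethyl-2H-chromen-7-ol | CC1(C)C=Cc2ccc(O)cc2O1 | intermediate
18 | 7-hydroxy-2,2-dimethyl-2H-chromene-6-carbaldehyde | CC1(C)C=Cc2cc(C=O)c(O)cc2O1 | intermediate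
19 | 7-(methoxymethoxy)-2,2-dimethyl-2H-chromene-6-carbaldehyde | CC1(C)C=Cc2cc(C=O)c(OCOC)cc2O1 | intermediate
20 | N-methoxy-N-methylacetamide | CC(=O)N(C)OC | starting material
21 | lithium enolate of N-methoxy-N-methylacetamide | C=C(O[Li])N(C)OC | intermediate
22 | racemic 3-hydroxy-N-methoxy-3-[7-(methoxymethoxy)-2,2-dimethyl-2H-chromen-6-yl]-N-methylpropanamide | OC(CC(=O)N(C)OC)c1cc2c(cc1OCOC)OC(C)(C)C=C2 | intermediate
23 | N-methoxy-3-[7-(methoxymethoxy)-2,2-dimethyl-2H-chromen-6-yl]-N-methyl-3-oxopropanamide | O=C(CC(=O)N(C)OC)c1cc2c(cc1OCOC)OC(C)(C)C=C2 | intermediate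
24 | (3S)-3-hydroxy-N-methoxy-3-[7-(methoxymethoxy)-2,2-dimethyl-2H-chromen-6-yl]-N-methylpropanamide | O[C@H](c1cc2c(cc1OCOC)OC(C)(C)C=C2)CC(=O)N(C)OC | intermediate
25 | (3S)-N-methoxy-3-[7-(methoxymethoxy)-2,2-dimethyl-2H-chromen-6-yl]-N-methyl-3-(trimethylsilyloxy)propanamide | C[Si](C)(C)O[C@H](c1cc2c(cc1OCOC)OC(C)(C)C=C2)CC(=O)N(C)OC | intermediate
26 | 3-[3-(tert-butyldimethylsilyloxy)-3-methylbutyl]-4,6-bis(methoxymethoxy)benzyne (triple bond between the future C8a and C4a) | CC(C)(O[Si](C)(C)C(C)(C)C)CCC1=C(OCOC)C=C(OCOC)C#C1 | intermediate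
27 | cesium (S)-alkoxide of 24 | [Cs+].[O-][C@H](c1cc2c(cc1OCOC)OC(C)(C)C=C2)CC(=O)N(C)OC | intermediate
28 | cesium salt of the (3S)-3-aryloxy Weinreb amide carbanion (negative charge on the ring carbon ortho to the new ether oxygen, the future C4a) | [Cs+].CC(C)(O[Si](C)(C)C(C)(C)C)CCc1c(OCOC)cc(OCOC)[c-]c1O[C@H](c1cc2c(cc1OCOC)OC(C)(C)C=C2)CC(=O)N(C)OC | intermediate
29 | cesium (2S)-8-[3-(tert-butyldimethylsilyloxy)-3-methylbutyl]-4-[methoxy(methyl)amino]-5,7-bis(methoxymethoxy)-2-[7-(methoxymethoxy)-2,2-dimethyl-2H-chromen-6-yl]chroman-4-olate (C4 configuration undefined) | [Cs+].CC(C)(O[Si](C)(C)C(C)(C)C)CCc1c(OCOC)cc(OCOC)c2c1O[C@H](c1cc3c(cc1OCOC)OC(C)(C)C=C3)CC2([O-])N(C)OC | intermediate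
30 | (2S)-8-[3-(tert-butyldimethylsilyloxy)-3-methylbutyl]-5,7-bis(methoxymethoxy)-2-[7-(methoxymethoxy)-2,2-dimethyl-2H-chromen-6-yl]chroman-4-one | CC(C)(O[Si](C)(C)C(C)(C)C)CCc1c(OCOC)cc(OCOC)c2c1O[C@H](c1cc3c(cc1OCOC)OC(C)(C)C=C3)CC2=O | intermediate
31 | (2S)-8-[3-(tert-butyldimethylsilyloxy)-3-methylbutyl]-2-[2,2-dimethyl-7-(trimethylsilyloxy)-2H-chromen-6-yl]-5,7-bis(trimethylsilyloxy)chroman-4-one | CC(C)(O[Si](C)(C)C(C)(C)C)CCc1c(O[Si](C)(C)C)cc(O[Si](C)(C)C)c2c1O[C@H](c1cc3c(cc1O[Si](C)(C)C)OC(C)(C)C=C3)CC2=O | intermediate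
32 | (2S)-5,7-dihydroxy-2-(7-hydroxy-2,2-dimethyl-2H-chromen-6-yl)-8-(3-hydroxy-3-methylbutyl)chroman-4-one | CC(C)(O)CCc1c(O)cc(O)c2c1O[C@H](c1cc3c(cc1O)OC(C)(C)C=C3)CC2=O | target

**Step count and risks**

Total step count: 15. Longest linear sequence: 9 steps (steps 7 to 15, starting from 15).

Steps most likely to fail:

1. Step 14 (the proposed annulation). What may go wrong: retro-aldol cleavage or β-elimination of the free alkoxide before it meets the aryne; protonation or α-deprotonation by the aryl carbanion in place of acylation, which leaves an open aryl ether or expels the aryloxide; attack of oxygen at the wrong aryne carbon. Fallback with known reactions, setting out from 8 and 23 and returning at 30: carbamate 8 is taken through the same silylation and lithiation as in step 5 (through 9 and 10), but the aryllithium is quenched with iodine to give the iodo carbamate F1. DBU/Et2NH in MeCN cleaves the carbamate to the iodophenol F2. Keto amide 23 is reduced with RuCl[(R,R)-TsDPEN](p-cymene) and HCO2H/Et3N to the (R)-alcohol F3. Mitsunobu etherification of F2 with F3 (PPh3, DIAD, toluene, 0 °C) should give, with inversion at the carbinol carbon, the (S)-aryl ether iodide F4. Iodine–lithium exchange (n-BuLi, THF, −78 °C) followed by Parham-type cycloacylation of the aryllithium on the Weinreb amide closes the same C4–C4a bond and gives 30 after NH4Cl quench.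

2. Step 5. What may go wrong: lithiation at the ring CH between the two MOM ethers or at the benzylic CH2 instead of the CH next to the carbamate; anionic ortho-Fries migration of the carbamoyl group; incomplete silylation of the tertiary alcohol, which then consumes base. Fallback that sets the regiochemistry by electrophilic halogenation instead of deprotonation, setting out from 7 and returning at 13 and 14: both hydroxy groups of 7 are silylated (TBSOTf, 2,6-lutidine, CH2Cl2) to the bis-silyl ether F5. The aryl silyl ether alone is cleaved (K2CO3, MeOH) to the phenol F6. Amine-catalysed ortho-selective bromination (NBS, i-Pr2NH cat., CH2Cl2) gives the bromophenol F7. O-Silylation with hexamethyldisilazane gives the O-trimethylsilyl bromoarene F8. n-BuLi in THF at −78 °C (bromine–lithium exchange followed by retro-Brook O-to-C silyl shift) gives the lithium salt of 13, which is triflated with PhNTf2 to 14.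

3. Step 15. What may go wrong: Lewis-acid-promoted opening of ring C (retro-oxa-Michael) or ionisation of the C2–O1 benzylic ether assisted by the ortho and para oxygens of ring B, both with loss of the C2 configuration; incomplete cleavage of the tertiary silyl ether; cyclisation of the freed tertiary carbinol onto the C7 phenol. Fallback by protic transacetalisation in two stages, setting out from 30 and returning at 32: HCl generated from AcCl (cat.) in MeOH at 0 °C → rt removes the three MOM groups as dimethoxymethane while the tertiary silyl ether stays on and shields the carbinol from ionisation, giving the silyl-protected triol F9. Buffered HF·pyridine in THF then removes the TBS group to give 32.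

Further compounds
F1 | step 14 | 2-[3-(tert-butyldimethylsilyloxy)-3-methylbutyl]-6-iodo-3,5-bis(methoxymethoxy)phenyl N-isopropylcarbamate | CC(C)NC(=O)Oc1c(I)c(OCOC)cc(OCOC)c1CCC(C)(C)O[Si](C)(C)C(C)(C)C
F2 | step 14 | 2-[3-(tert-butyldimethylsilyloxy)-3-methylbutyl]-6-iodo-3,5-bis(methoxymethoxy)phenol | Oc1c(I)c(OCOC)cc(OCOC)c1CCC(C)(C)O[Si](C)(C)C(C)(C)C
F3 | step 14 | (3R)-3-hydroxy-N-methoxy-3-[7-(methoxymethoxy)-2,2-dimethyl-2H-chromen-6-yl]-N-methylpropanamide | O[C@@H](c1cc2c(cc1OCOC)OC(C)(C)C=C2)CC(=O)N(C)OC
F4 | step 14 | (3S)-3-{2-[3-(tert-butyldimethylsilyloxy)-3-methylbutyl]-6-iodo-3,5-bis(methoxymethoxy)phenoxy}-N-methoxy-3-[7-(methoxymethoxy)-2,2-dimethyl-2H-chromen-6-yl]-N-methylpropanamide | CC(C)(O[Si](C)(C)C(C)(C)C)CCc1c(OCOC)cc(OCOC)c(I)c1O[C@H](c1cc2c(cc1OCOC)OC(C)(C)C=C2)CC(=O)N(C)OC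
F5 | step 5 | tert-butyl{2-[3-(tert-butyldimethylsilyloxy)-3-methylbutyl]-3,5-bis(methoxymethoxy)phenoxy}dimethylsilane | CC(C)(O[Si](C)(C)C(C)(C)C)CCc1c(O[Si](C)(C)C(C)(C)C)cc(OCOC)cc1OCOC
F6 | step 5 | 2-[3-(tert-butyldimethylsilyloxy)-3-methylbutyl]-3,5-bis(methoxymethoxy)phenol | CC(C)(O[Si](C)(C)C(C)(C)C)CCc1c(O)cc(OCOC)cc1OCOC
F7 | step 5 | 6-bromo-2-[3-(tert-butyldimethylsilyloxy)-3-methylbutyl]-3,5-bis(methoxymethoxy)phenol | CC(C)(O[Si](C)(C)C(C)(C)C)CCc1c(O)c(Br)c(OCOC)cc1OCOC
F8 | step 5 | {6-bromo-2-[3-(tert-butyldimethylsilyloxy)-3-methylbutyl]-3,5-bis(methoxymethoxy)phenoxy}trimethylsilane | CC(C)(O[Si](C)(C)C(C)(C)C)CCc1c(O[Si](C)(C)C)c(Br)c(OCOC)cc1OCOC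
F9 | step 15 | (2S)-8-[3-(tert-butyldimethylsilyloxy)-3-methylbutyl]-5,7-dihydroxy-2-(7-hydroxy-2,2-dimethyl-2H-chromen-6-yl)chroman-4-one | CC(C)(O[Si](C)(C)C(C)(C)C)CCc1c(O)cc(O)c2c1O[C@H](c1cc3c(cc1O)OC(C)(C)C=C3)CC2=O
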